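**Retrosynthetic overview**
1. Numbering: each half is numbered as an isochroman (C1, O2, C3, C4, C4a, C5–C8, C8a), with primes for the lactone half. Ring A is the quinone-methide carbocycle, ring B its pyran, ring C the lactone-half arene and ring D the δ-lactone.
2. Feature the route rests on: ring C with its carboxyl carbon C1' is a resorcylate. It is the chain C1'–C8a'–C8'–C7'–C6'–C5'–C4a', oxygenated at C1', C8', C6' and C4a', and folded so that only the C4a'–C8a' bond is missing. Cutting that bond gives a diketo-dioxinone that already carries the C5' methyl, the C4'/C3' arm and, through the CH2 bridge on C7', all of ring A.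
3. The chain is cut at C4a'–C5' (dianion aldol with a Fráter–Seebach-derived aldehyde, then oxidation), at C6'–C7' (γ-propanoylation) and at bridge–C7' (γ-alkylation of 2,2,6-trimethyl-1,3-dioxin-4-one). It is grown in two stages because a β-keto acyl donor would only protonate the dienolate.
4. Ring A comes from 5-bromoresorcinol. The arm is made by anti opening of cis-2,3-epoxybutane, which is meso and gives a racemate, so a lipase resolution makes C3/C4 single-handed. The C5 methyl comes from bromination/methylation and the bridge carbon from directed lithiation at C7.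
5. Ring order: A (bought), C (step 18), D (fluoride-triggered lactonisation on C1'), B last. C1 is added after debenzylation to C8a, the only free arene carbon, so no acid-labile electron-rich aryl acetal has to pass through bromide and enolate chemistry.

Key step: step 18

Abbreviations: Bn = benzyl; TBS = tert-butyldimethylsilyl; Ar = 2,6-bis(benzyloxy)-3-methyl-4-[(2S,3R)-3-(TBS-oxy)butan-2-yl]phenyl, the protected ring A unit bonded through C7.

Assumption: C7', C5' and the carbinol carbon C4a' of the open-chain and cyclic aldol compounds are carried as epimer mixtures and drawn without configuration, since step 18 makes them all sp2. The CIP letter of C4' changes along the route (R next to a carbonyl, S next to the arene), but its spatial arrangement never does.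

**Route**

Step 1
Reactants: 1 5-bromoresorcinol
Product: 2 1,3-bis(benzyloxy)-5-bromobenzene
Conditions: BnBr (2.2 equiv), K2CO3, DMF, rt
Reagents that add atoms: benzyl bromide, BrCc1ccccc1
Why: Williamson ether synthesis on both phenols should be clean, and benzyl ethers withstand the organolithium, enolate, oxidation and fluoride steps yet leave by neutral hydrogenolysis without releasing formaldehyde next to the free C8a position.

Step 2
Reactants: 2 1,3-bis(benzyloxy)-5-bromobenzene; 3 cis-2,3-epoxybutane (meso)
Product: 5 rac-(2R*,3S*)-3-[3,5-bis(benzyloxy)phenyl]butan-2-ol (threo racemate), via aryllithium 4 (not isolated)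
Conditions: n-BuLi, THF, −78 °C; then 3, BF3·OEt2, −78 °C
Reagents that add atoms: none
Why: Bromine–lithium exchange followed by BF3-assisted SN2 opening of the epoxide with inversion at the attacked carbon turns the cis epoxide into the threo relative configuration of C3/C4 only, but as a racemate because the two carbons of the meso epoxide are enantiotopic.

Step 3
Reactants: 5 rac-(2R*,3S*)-3-[3,5-bis(benzyloxy)phenyl]butan-2-ol
Product: 6 (2R,3S)-3-[3,5-bis(benzyloxy)phenyl]butan-2-yl acetate
Conditions: immobilised Candida antarctica lipase B, vinyl acetate, t-BuOMe, 30 °C, stopped just below half conversion; chromatography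
Reagents that add atoms: vinyl acetate, C=COC(C)=O
Why: Lipase-catalysed kinetic resolution by irreversible transesterification, in which the enzyme's discrimination between the methyl and the large group makes the (2R)-carbinol acylate much faster, should deliver the (2R,3S)-acetate as one enantiomer and so fixes the absolute configuration of C3 (R) and C4 (S).

Step 4
Reactants: 6 (2R,3S)-3-[3,5-bis(benzyloxy)phenyl]butan-2-yl acetate
Product: 7 (2R,3S)-3-[3,5-bis(benzyloxy)phenyl]butan-2-ol
Conditions: K2CO3 (cat), MeOH, rt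
Reagents that add atoms: none
Why: Base-catalysed transesterification with methanol cleaves only the acyl–oxygen bond, so both stereocenters stay untouched.

Step 5
Reactants: 7 (2R,3S)-3-[3,5-bis(benzyloxy)phenyl]butan-2-ol
Product: 8 TBS ether of 7
Conditions: TBSCl, imidazole, DMF, rt
Reagents that add atoms: tert-butyldimethylsilyl chloride, CC(C)(C)[Si](C)(C)Cl
Why: Imidazole-promoted silylation masks the C3 hydroxyl against the organolithium and enolate steps, and the later fluoride treatment removes it together with the C3' silyl ether.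

Step 6
Reactants: 8 TBS ether of 7
Product: 9 TBS ether of (2R,3S)-3-[3,5-bis(benzyloxy)-2-bromophenyl]butan-2-ol (bromine on the future C5)
Conditions: NBS (1.0 equiv), MeCN, 0 °C
Reagents that add atoms: N-bromosuccinimide, O=C1CCC(=O)N1Br
Why: Electrophilic aromatic bromination of a 5-alkylresorcinol diether goes para to one ether oxygen rather than between the two oxygens, and the two such positions are equivalent, so a single monobromide is expected.

Step 7
Reactants: 9 C5 bromide
Product: 11 TBS ether of (2R,3S)-3-[3,5-bis(benzyloxy)-2-methylphenyl]butan-2-ol, via C5 aryllithium 10 (not isolated)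
Conditions: n-BuLi, THF, −78 °C; then MeI, −78 °C to rt
Reagents that add atoms: iodomethane, CI
Why: Bromine–lithium exchange outruns any deprotonation at −78 °C, and the aryllithium is methylated by SN2 attack on iodomethane, which installs the C5 methyl group.

Step 8
Reactants: 11 C5-methyl arene
Product: 13 2,6-bis(benzyloxy)-3-methyl-4-[(2S,3R)-3-(TBS-oxy)butan-2-yl]benzaldehyde (ArCHO), via C7 aryllithium 12 (not isolated)
Conditions: n-BuLi, TMEDA, THF, 0 °C; then DMF, 0 °C to rt
Reagents that add atoms: N,N-dimethylformamide, CN(C)C=O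
Why: Directed ortho-metalation takes the C7 hydrogen because it lies between two coordinating ether oxygens, whereas C8a–H has only one such neighbour and the bulky arm beside it, and DMF then formylates the aryllithium.

Step 9
Reactants: 13 ArCHO
Product: 14 ArCH2OH
Conditions: NaBH4, MeOH–THF, 0 °C
Reagents that add atoms: none
Why: Borohydride reduction of the aldehyde is chemoselective, since no other reducible group is present.

Step 10
Reactants: 14 ArCH2OH
Product: 15 ArCH2Br
Conditions: CBr4, PPh3, CH2Cl2, 0 °C; short silica plug, used at once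
Reagents that add atoms: tetrabromomethane, BrC(Br)(Br)Br
Why: The Appel reaction turns the primary benzylic alcohol into the bromide under essentially neutral conditions that spare the silyl ether, and immediate use allows for the lability of this electron-rich bromide.

Step 11
Reactants: 16 methyl (R)-3-hydroxybutanoate
Product: 18 methyl (2R,3R)-3-hydroxy-2-methylbutanoate, via dilithium dianion 17 (not isolated)
Conditions: LiN(i-Pr)2 (LDA, 2.2 equiv), THF, −78 to −20 °C; then MeI, DMPU, −78 to 0 °C
Reagents that add atoms: iodomethane, CI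
Why: In the Fráter–Seebach alkylation the lithium-chelated alkoxide enolate is methylated on the face opposite to the C3' methyl group, which sets C4' anti to the pool-derived C3' and gives the (2R,3R)-ester.

Step 12
Reactants: 18 methyl (2R,3R)-3-hydroxy-2-methylbutanoate
Product: 19 methyl (2R,3R)-3-(TBS-oxy)-2-methylbutanoate
Conditions: TBSCl, imidazole, DMF, rt
Reagents that add atoms: tert-butyldimethylsilyl chloride, CC(C)(C)[Si](C)(C)Cl
Why: Imidazole-promoted silylation blocks the C3' hydroxyl so that it cannot add to the poly-carbonyl chain before ring C exists.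

Step 13
Reactants: 19 methyl (2R,3R)-3-(TBS-oxy)-2-methylbutanoate
Product: 20 (2R,3R)-3-(TBS-oxy)-2-methylbutanal
Conditions: i-Bu2AlH (1.1 equiv), CH2Cl2, −78 °C; aq potassium sodium tartrate; used crude
Reagents that add atoms: none
Why: Partial reduction of the ester stops at the aluminium hemiacetal at −78 °C, and the non-basic work-up and prompt use keep the α-stereocenter C4' intact.

Step 14
Reactants: 21 2,2,6-trimethyl-4H-1,3-dioxin-4-one; 15 ArCH2Br
Product: 23 6-(2-Ar-ethyl)-2,2-dimethyl-4H-1,3-dioxin-4-one, via lithium dienolate 22 (not isolated)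
Conditions: 21 (3 equiv), LDA, THF–DMPU, −78 °C; then 15, −78 to −20 °C
Reagents that add atoms: none
Why: γ-Alkylation of the cross-conjugated dioxinone dienolate by a reactive benzylic halide in a dipolar cosolvent forms the bridge–C7' bond, and an excess of the cheap dienolate should consume the labile bromide quickly.

Step 15
Reactants: 23 6-(2-Ar-ethyl)-2,2-dimethyl-4H-1,3-dioxin-4-one
Product: 25 6-(1-Ar-3-oxopentan-2-yl)-2,2-dimethyl-4H-1,3-dioxin-4-one (keto-dioxinone), via lithium dienolate 24 (not isolated)
Conditions: LiN(SiMe3)2 (2.2 equiv), THF, −78 °C; then EtCOCl (1.1 equiv), −78 °C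
Reagents that add atoms: propanoyl chloride, CCC(Cl)=O
Why: Claisen-type γ-C-acylation of the dioxinone dienolate builds C6'–C7', the second equivalent of the hindered base takes up the more acidic product, and a plain propanoyl unit is used because a β-keto acyl donor would merely be deprotonated.

Step 16
Reactants: 25 keto-dioxinone; 20 (2R,3R)-3-(TBS-oxy)-2-methylbutanal
Product: 27 6-[(6S,7R)-1-Ar-5-hydroxy-4,6-dimethyl-3-oxo-7-(TBS-oxy)octan-2-yl]-2,2-dimethyl-4H-1,3-dioxin-4-one (aldol), via dilithium dianion 26 (not isolated)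
Conditions: LDA (2.2 equiv), THF, −78 to −40 °C; then 20, −78 °C
Reagents that add atoms: none
Why: In this aldol addition the keto-dioxinone dianion reacts, like a β-keto ester dianion, at the carbon deprotonated last (C5'), which forms C4a'–C5' without touching C4' and creates only centres that steps 17 and 18 erase.

Step 17
Reactants: 27 aldol
Product: 28 6-[(6R,7R)-1-Ar-4,6-dimethyl-3,5-dioxo-7-(TBS-oxy)octan-2-yl]-2,2-dimethyl-4H-1,3-dioxin-4-one (diketo-dioxinone)
Conditions: Dess–Martin periodinane (1.2 equiv), CH2Cl2, 0 °C to rt; used without storage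
Reagents that add atoms: none
Why: Dess–Martin oxidation converts the β-hydroxy ketone into the 2-methyl-1,3-diketone under nearly neutral conditions that spare the silyl ethers, the dioxinone and the C4' stereocenter.

Step 18
Reactants: 28 diketo-dioxinone
Product: 30 8-(Ar-methyl)-7-hydroxy-2,2,6-trimethyl-5-[(2S,3R)-3-(TBS-oxy)butan-2-yl]-4H-1,3-benzodioxin-4-one (bridged benzodioxinone resorcylate), via cyclic aldol 29 (not isolated)
Conditions: Et3N (5 equiv), CH2Cl2, rt
Reagents that add atoms: none
Why: Et3N removes the most acidic proton, C7'–H, and the resulting cross-conjugated dienolate attacks the C4a' ketone through its α-carbon C8a' (intramolecular vinylogous aldol addition) to give carbinol 29, after which loss of water across C8a'–C4a' and enolisation of the C6' ketone with loss of C5'–H aromatise ring C. This is the known base-mediated aldol aromatisation of diketo-dioxinones to isopropylidene-protected resorcylates, applied here to a chain substituted at both C5' and C7'. Ring C closes in a 6-(enolendo)-exo-trig mode, with the C4a' carbonyl oxygen staying outside the new six-membered ring. No stereocenter is created: the epimeric centres C5' and C7' (and C4a' of 29) become sp2, while C3', C4', C3 and C4 are only carried along. The step needs C- over O-cyclisation, and this is secured by an amine base at room temperature (no acid or heat, so neither pyranone closure through an enol oxygen nor acylketene formation is opened) and by the 2-methyl-1,3-diketone, which is little enolised and keeps C4a' electrophilic. It also needs C4' to hold its configuration and the C3' silyloxy group not to β-eliminate, and this is secured because the far more acidic C5'–H and C7'–H take up the weak base.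

Step 19
Reactants: 30 bridged benzodioxinone resorcylate
Product: 32 (3R,4S)-7-{2,6-bis(benzyloxy)-4-[(2S,3R)-3-hydroxybutan-2-yl]-3-methylbenzyl}-6,8-dihydroxy-3,4,5-trimethylisochroman-1-one, via diol 31 (not isolated)
Conditions: n-Bu4NF (5 equiv), THF, 0 to 40 °C
Reagents that add atoms: none
Why: Fluoride desilylation frees both secondary alcohols, and the C3' alkoxide, held next to C1', opens the benzodioxinone by 6-exo-trig intramolecular transesterification with loss of acetone, which closes ring D with retention at C3' while the C3 alkoxide has no acyl group within reach.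

Step 20
Reactants: 32 dibenzyl ether lactone
Product: 33 (3R,4S)-7-{2,6-dihydroxy-4-[(2S,3R)-3-hydroxybutan-2-yl]-3-methylbenzyl}-6,8-dihydroxy-3,4,5-trimethylisochroman-1-one
Conditions: H2 (1 atm), 10% Pd/C, EtOAc–MeOH, rt
Reagents that add atoms: none
Why: Catalytic hydrogenolysis cleaves only the two O-benzyl bonds, because the diarylmethane bridge and the homobenzylic lactone C–O bond are not activated, and it has to precede ring B because the quinone methide would itself be reduced.

Step 21
Reactants: 33 tetraphenol alcohol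
Product: 35 dicitrinone G, via 1-ethoxyisochroman 34 (not isolated)
Conditions: HC(OEt)3, CF3CO2H, CH2Cl2, 0 °C to rt; then 1 M aq HCl
Reagents that add atoms: triethyl orthoformate, CCOC(OCC)OCC
Why: In this acid-promoted orthoformate formylation–cyclisation (oxa-Pictet–Spengler type, a known way to close this kind of pyrano-quinone methide) the C3 hydroxyl enters the orthoester, the derived dialkoxycarbenium ion is attacked by C8a, which is the only unsubstituted arene carbon, lies ortho to O8 and para to O6 and is the only position the tether can reach, and loss of ethanol from 34 gives the quinone methide with C3 and C4 untouched.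

**Compound list**
1 | 5-bromoresorcinol | Oc1cc(O)cc(Br)c1 | starting material
2 | 1,3-bis(benzyloxy)-5-bromobenzene | Brc1cc(OCc2ccccc2)cc(OCc2ccccc2)c1 | intermediate
3 | cis-2,3-epoxybutane (meso) | C[C@H]1O[C@H]1C | starting material
4 | 3,5-bis(benzyloxy)phenyllithium (not isolated) | [Li]c1cc(OCc2ccccc2)cc(OCc2ccccc2)c1 | intermediate
5 | rac-(2R*,3S*)-3-[3,5-bis(benzyloxy)phenyl]butan-2-ol (racemate, the (2R,3S) enantiomer drawn) | C(c1ccccc1)Oc1cc(OCc2ccccc2)cc(c1)[C@H](C)[C@@H](C)O | intermediate
6 | (2R,3S)-3-[3,5-bis(benzyloxy)phenyl]butan-2-yl acetate | C(c1ccccc1)Oc1cc(OCc2ccccc2)cc(c1)[C@H](C)[C@@H](C)OC(C)=O | intermediate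
7 | (2R,3S)-3-[3,5-bis(benzyloxy)phenyl]butan-2-ol (single enantiomer) | C(c1ccccc1)Oc1cc(OCc2ccccc2)cc(c1)[C@H](C)[C@@H](C)O | intermediate
8 | TBS ether of 7 | C(c1ccccc1)Oc1cc(OCc2ccccc2)cc(c1)[C@H](C)[C@@H](C)O[Si](C)(C)C(C)(C)C | intermediate
9 | TBS ether of (2R,3S)-3-[3,5-bis(benzyloxy)-2-bromophenyl]butan-2-ol | Brc1c(OCc2ccccc2)cc(OCc2ccccc2)cc1[C@H](C)[C@@H](C)O[Si](C)(C)C(C)(C)C | intermediate
10 | C5 aryllithium from 9 (not isolated) | [Li]c1c(OCc2ccccc2)cc(OCc2ccccc2)cc1[C@H](C)[C@@H](C)O[Si](C)(C)C(C)(C)C | intermediate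
11 | TBS ether of (2R,3S)-3-[3,5-bis(benzyloxy)-2-methylphenyl]butan-2-ol | Cc1c(OCc2ccccc2)cc(OCc2ccccc2)cc1[C@H](C)[C@@H](C)O[Si](C)(C)C(C)(C)C | intermediate
12 | C7 aryllithium from 11 (ArLi, not isolated) | [Li]c1c(OCc2ccccc2)cc([C@H](C)[C@@H](C)O[Si](C)(C)C(C)(C)C)c(C)c1OCc1ccccc1 | intermediate
13 | 2,6-bis(benzyloxy)-3-methyl-4-[(2S,3R)-3-(TBS-oxy)butan-2-yl]benzaldehyde | O=Cc1c(OCc2ccccc2)cc([C@H](C)[C@@H](C)O[Si](C)(C)C(C)(C)C)c(C)c1OCc1ccccc1 | intermediate
14 | {2,6-bis(benzyloxy)-3-methyl-4-[(2S,3R)-3-(TBS-oxy)butan-2-yl]phenyl}methanol | OCc1c(OCc2ccccc2)cc([C@H](C)[C@@H](C)O[Si](C)(C)C(C)(C)C)c(C)c1OCc1ccccc1 | intermediate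
15 | 2,6-bis(benzyloxy)-3-methyl-4-[(2S,3R)-3-(TBS-oxy)butan-2-yl]benzyl bromide | BrCc1c(OCc2ccccc2)cc([C@H](C)[C@@H](C)O[Si](C)(C)C(C)(C)C)c(C)c1OCc1ccccc1 | intermediate
16 | methyl (R)-3-hydroxybutanoate | O[C@H](C)CC(=O)OC | starting material
17 | dilithium alkoxide enolate of 16 (not isolated) | COC(O[Li])=C[C@@H](C)O[Li] | intermediate
18 | methyl (2R,3R)-3-hydroxy-2-methylbutanoate | COC(=O)[C@H](C)[C@@H](C)O | intermediate
19 | methyl (2R,3R)-3-(TBS-oxy)-2-methylbutanoate | COC(=O)[C@H](C)[C@@H](C)O[Si](C)(C)C(C)(C)C | intermediate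
20 | (2R,3R)-3-(TBS-oxy)-2-methylbutanal | O=C[C@H](C)[C@@H](C)O[Si](C)(C)C(C)(C)C | intermediate
21 | 2,2,6-trimethyl-4H-1,3-dioxin-4-one | CC1=CC(=O)OC(C)(C)O1 | starting material
22 | lithium dienolate of 21 (not isolated) | C=C1C=C(O[Li])OC(C)(C)O1 | intermediate
23 | 6-(2-Ar-ethyl)-2,2-dimethyl-4H-1,3-dioxin-4-one | CC1(C)OC(=O)C=C(O1)CCc1c(OCc2ccccc2)cc([C@H](C)[C@@H](C)O[Si](C)(C)C(C)(C)C)c(C)c1OCc1ccccc1 | intermediate
24 | lithium dienolate of 23 (not isolated) | CC1(C)OC(O[Li])=CC(=CCc2c(OCc3ccccc3)cc([C@H](C)[C@@H](C)O[Si](C)(C)C(C)(C)C)c(C)c2OCc2ccccc2)O1 | intermediate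
25 | keto-dioxinone, 6-(1-Ar-3-oxopentan-2-yl)-2,2-dimethyl-4H-1,3-dioxin-4-one (C7' epimers) | CC1(C)OC(=O)C=C(O1)C(Cc1c(OCc2ccccc2)cc([C@H](C)[C@@H](C)O[Si](C)(C)C(C)(C)C)c(C)c1OCc1ccccc1)C(=O)CC | intermediate
26 | dilithium dianion of 25 (not isolated) | CC=C(O[Li])C(Cc1c(OCc2ccccc2)cc([C@H](C)[C@@H](C)O[Si](C)(C)C(C)(C)C)c(C)c1OCc1ccccc1)=C1C=C(O[Li])OC(C)(C)O1 | intermediate
27 | aldol, C4a' carbinol (epimers at C7', C5', C4a'; C3' R, C4' S) | CC1(C)OC(=O)C=C(O1)C(Cc1c(OCc2ccccc2)cc([C@H](C)[C@@H](C)O[Si](C)(C)C(C)(C)C)c(C)c1OCc1ccccc1)C(=O)C(C)C(O)[C@H](C)[C@@H](C)O[Si](C)(C)C(C)(C)C | intermediate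
28 | diketo-dioxinone, key-step precursor (epimers at C7', C5'; C3' R, C4' R) | CC1(C)OC(=O)C=C(O1)C(Cc1c(OCc2ccccc2)cc([C@H](C)[C@@H](C)O[Si](C)(C)C(C)(C)C)c(C)c1OCc1ccccc1)C(=O)C(C)C(=O)[C@H](C)[C@@H](C)O[Si](C)(C)C(C)(C)C | intermediate
29 | cyclic aldol with the C4a'–C8a' bond formed, before dehydration (not isolated) | CC1(C)OC(=O)C2C(O1)=C(Cc3c(OCc4ccccc4)cc([C@H](C)[C@@H](C)O[Si](C)(C)C(C)(C)C)c(C)c3OCc3ccccc3)C(=O)C(C)C2(O)[C@H](C)[C@@H](C)O[Si](C)(C)C(C)(C)C | intermediate
30 | bridged benzodioxinone resorcylate, key-step product | CC1(C)OC(=O)c2c(O1)c(Cc3c(OCc4ccccc4)cc([C@H](C)[C@@H](C)O[Si](C)(C)C(C)(C)C)c(C)c3OCc3ccccc3)c(O)c(C)c2[C@H](C)[C@@H](C)O[Si](C)(C)C(C)(C)C | intermediate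
31 | bis-desilylated diol of 30 (not isolated) | CC1(C)OC(=O)c2c(O1)c(Cc3c(OCc4ccccc4)cc([C@H](C)[C@@H](C)O)c(C)c3OCc3ccccc3)c(O)c(C)c2[C@H](C)[C@@H](C)O | intermediate
32 | dibenzyl ether lactone (rings A, C, D) | Cc1c(OCc2ccccc2)c(Cc2c(O)c(C)c3c(c2O)C(=O)O[C@H](C)[C@H]3C)c(OCc2ccccc2)cc1[C@H](C)[C@@H](C)O | intermediate
33 | tetraphenol alcohol lactone | Cc1c(O)c(Cc2c(O)c(C)c3c(c2O)C(=O)O[C@H](C)[C@H]3C)c(O)cc1[C@H](C)[C@@H](C)O | intermediate
34 | 1-ethoxyisochroman (C1 epimers, not isolated) | CCOC1O[C@H](C)[C@@H](C)c2c(C)c(O)c(Cc3c(O)c(C)c4c(c3O)C(=O)O[C@H](C)[C@H]4C)c(O)c12 | intermediate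
35 | dicitrinone G, (3R,4S,3'R,4'S) | CC1=C2C(=CO[C@H](C)[C@H]2C)C(=O)C(Cc2c(O)c(C)c3c(c2O)C(=O)O[C@H](C)[C@H]3C)=C1O | target

**Step count**
Total steps: 21. Longest linear sequence: 18 steps (steps 1–10, then 14–21).

**The three steps most likely to fail**

Step 18 (key step).
- What may go wrong: the C8a'–C4a' closure may be too slow at a ketone that is branched on both sides. O-cyclisation through an enol oxygen, retro-Claisen cleavage at C7' or β-elimination of the C3' silyloxy group could then take over.
- Fallback: it sets out from 28 and comes back at 32. Compound 28 is heated in toluene at 110 °C with methanol. The dioxinone opens by cycloreversion with loss of acetone and methanol is taken up, which should give the methyl 3,5,7-trioxo ester F1.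
- In the methyl 3,5,7-trioxo ester F1, C8a' is the CH2 of an open β-keto ester, a more acidic and less encumbered carbon nucleophile. Cs2CO3 in MeOH followed by AcOH should then close and dehydrate it by the known triketo-ester aldol aromatisation to the methyl resorcylate F2.
- n-Bu4NF in THF, followed by catalytic p-TsOH in warm toluene if lactonisation lags, removes both silyl groups and closes ring D with loss of methanol to give 32.

Step 16 (dianion aldol).
- What may go wrong: the second deprotonation of the α-substituted keto-dioxinone may be incomplete, the enolisable aldehyde may transfer a proton to the dianion, and the adduct may undergo retro-aldol cleavage on work-up.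
- Fallback: it sets out from 20 and 23 and comes back at 27. The order of bond formation is reversed, so that C4a'–C5' is made first on a small fragment and C6'–C7' last.
- N-methoxy-N-methylpropanamide is deprotonated with LDA and added to 20 to give the β-hydroxy Weinreb amide F3. Et3SiCl and imidazole convert this into the triethylsilyl ether F4.
- Dienolate 24 (from 23 and LDA) is acylated with the triethylsilyl ether F4. The chelated tetrahedral adduct survives until work-up, so the acidic product cannot quench the dienolate. This should give the silyloxy keto-dioxinone F5.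
- Pyridinium p-toluenesulfonate in MeOH removes the triethylsilyl group selectively in the presence of the two TBS ethers and gives 27.

Step 14 (γ-alkylation).
- What may go wrong: the very electron-rich bromide 15 may ionise and self-condense, and the dienolate may undergo competing α-alkylation or double alkylation.
- Fallback: it sets out from 13 and comes back at 23. The dioxinone ring is built around the side chain, so no benzylic halide is needed.
- Reductive Knoevenagel alkylation of Meldrum's acid with 13 (Hantzsch ester, catalytic L-proline, EtOH) should give the 5-(Ar-methyl) Meldrum's acid F6.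
- Heating this in wet DMF at 100 °C hydrolyses and decarboxylates it to the 3-Ar-propanoic acid F7.
- Coupling with Meldrum's acid (EDC·HCl, DMAP, CH2Cl2) gives the acyl Meldrum's acid F8. Refluxing this in toluene with acetone releases CO2, and the ketene so formed is captured by acetone as dioxinone 23.

**Further compounds**
F1 | step 18 | methyl 4-(Ar-methyl)-6,8-dimethyl-3,5,7-trioxo-9-(TBS-oxy)decanoate (methyl 3,5,7-trioxo ester) | COC(=O)CC(=O)C(Cc1c(OCc2ccccc2)cc([C@H](C)[C@@H](C)O[Si](C)(C)C(C)(C)C)c(C)c1OCc1ccccc1)C(=O)C(C)C(=O)[C@H](C)[C@@H](C)O[Si](C)(C)C(C)(C)C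
F2 | step 18 | methyl 3-(Ar-methyl)-2,4-dihydroxy-5-methyl-6-[(2S,3R)-3-(TBS-oxy)butan-2-yl]benzoate (methyl resorcylate) | COC(=O)c1c(O)c(Cc2c(OCc3ccccc3)cc([C@H](C)[C@@H](C)O[Si](C)(C)C(C)(C)C)c(C)c2OCc2ccccc2)c(O)c(C)c1[C@H](C)[C@@H](C)O[Si](C)(C)C(C)(C)C
F3 | step 16 | 3-hydroxy-N-methoxy-N,2,4-trimethyl-5-(TBS-oxy)hexanamide (β-hydroxy Weinreb amide, epimers at C2 and C3) | CON(C)C(=O)C(C)C(O)[C@H](C)[C@@H](C)O[Si](C)(C)C(C)(C)C
F4 | step 16 | triethylsilyl ether of F3 | CON(C)C(=O)C(C)C(O[Si](CC)(CC)CC)[C@H](C)[C@@H](C)O[Si](C)(C)C(C)(C)C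
F5 | step 16 | silyloxy keto-dioxinone, the C4a' triethylsilyl ether of 27 | CC1(C)OC(=O)C=C(O1)C(Cc1c(OCc2ccccc2)cc([C@H](C)[C@@H](C)O[Si](C)(C)C(C)(C)C)c(C)c1OCc1ccccc1)C(=O)C(C)C(O[Si](CC)(CC)CC)[C@H](C)[C@@H](C)O[Si](C)(C)C(C)(C)C
F6 | step 14 | 5-(Ar-methyl)-2,2-dimethyl-1,3-dioxane-4,6-dione | CC1(C)OC(=O)C(Cc2c(OCc3ccccc3)cc([C@H](C)[C@@H](C)O[Si](C)(C)C(C)(C)C)c(C)c2OCc2ccccc2)C(=O)O1
F7 | step 14 | 3-Ar-propanoic acid | OC(=O)CCc1c(OCc2ccccc2)cc([C@H](C)[C@@H](C)O[Si](C)(C)C(C)(C)C)c(C)c1OCc1ccccc1
F8 | step 14 | 5-(3-Ar-propanoyl)-2,2-dimethyl-1,3-dioxane-4,6-dione | CC1(C)OC(=O)C(C(=O)CCc2c(OCc3ccccc3)cc([C@H](C)[C@@H](C)O[Si](C)(C)C(C)(C)C)c(C)c2OCc2ccccc2)C(=O)O1
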